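**Retrosynthetic overview**
1. The last disconnection is the bond between the bridge CH2 and C3 of the pyrone. It gives the C7 dimethylaminomethyl (Mannich) derivative of an (R)-2-isopropenyl-2,3-dihydrobenzofuran, which is a latent o-quinone methide, and 6-ethyl-4-hydroxy-5-methyl-2-pyrone. This union copies the presumed biosynthesis of methylene-bridged phloroglucinol–pyrone dimers.
2. Enabling feature: the bridge carbon sits on C7 of the benzene ring, ortho to the C6–OH and para to the C4–OH, so a leaving group on it is pushed out to give an o-quinone methide. C3 of the pyrone lies between the C4 enol and the C2 lactone carbonyl and is the only free ring carbon, because C5 carries CH3.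
3. The dihydrofuran ring comes from forming the C2–O bond by Pd-catalysed asymmetric allylic etherification of an (E)-allylic carbonate side chain on phlorisobutyrophenone. This step sets C2 (R).
4. The side chain comes from 2-methyl-2-vinyloxirane and the ketone from Friedel–Crafts acylation of phloroglucinol. The pyrone comes from γ-acylation of a β-keto ester dianion followed by lactonisation.
5. Ring order: the benzene ring is bought, the dihydrofuran ring is closed in step 5, and the pyrone ring is closed in step 8 on a parallel branch. No ring is closed after the union.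

Key step: step 9

Assumption: the (R,R) ligand is assigned to the (R) product by analogy with the cyclisation of simpler o-(4-carbonyloxy-3-methylbut-2-enyl)phenols. If the sense is opposite on this substrate, the (S,S) ligand is used and nothing else changes.

**Step 1**
Reactants: 1 phloroglucinol (benzene-1,3,5-triol); 2 isobutyryl chloride
Product: 3 phlorisobutyrophenone [2-methyl-1-(2,4,6-trihydroxyphenyl)propan-1-one]
Conditions: AlCl3 (3.5 equiv), CH2Cl2–PhNO2, 40 °C; then ice/aq HCl
Reagents that add atoms: none
Why: Friedel–Crafts acylation of the threefold activated ring should stop at the monoketone because the chelated aryl ketone–aluminium complex is deactivated towards a second acylation.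

**Step 2**
Reactants: 4 2-methyl-2-vinyloxirane (racemic)
Product: 5 (E)-4-chloro-2-methylbut-2-en-1-ol
Conditions: TiCl4 (1.1 equiv), CH2Cl2, −85 °C; then 1 M HCl
Reagents that add atoms: titanium tetrachloride, Cl[Ti](Cl)(Cl)Cl
Why: Lewis-acid-promoted SN2' opening of a vinyl epoxide, in which titanium binds the epoxide oxygen and chloride is delivered to the vinyl terminus, the transoid allyl geometry giving the E-trisubstituted alkene while the stereocentre of racemic 4 disappears.

**Step 3**
Reactants: 5 (E)-4-chloro-2-methylbut-2-en-1-ol
Product: 6 (E)-4-chloro-2-methylbut-2-en-1-yl methyl carbonate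
Conditions: ClCO2Me (1.2 equiv), pyridine (1.5 equiv), CH2Cl2, 0 °C
Reagents that add atoms: methyl chloroformate, COC(=O)Cl
Why: O-acylation of the primary allylic alcohol with a chloroformate (carbonate formation) at a temperature at which pyridine should not displace the allylic chloride.

**Step 4**
Reactants: 3 phlorisobutyrophenone (2.0 equiv); 6 (E)-4-chloro-2-methylbut-2-en-1-yl methyl carbonate
Product: 7 (2E)-2-methyl-4-[2,4,6-trihydroxy-3-(2-methylpropanoyl)phenyl]but-2-en-1-yl methyl carbonate
Conditions: DBU (1.0 equiv), NaI (10 mol %), THF, 0 °C to rt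
Reagents that add atoms: none
Why: Base-mediated C-allylation of an acylphloroglucinol, the reaction type used for C-prenylation of such phenols, in which the delocalised monoanion reacts through ring carbon as a vinylogous triketone enolate in an SN2 displacement at the primary allylic halide, the excess of 3 holds back a second alkylation, and the allylic carbonate is inert without palladium.

**Step 5**
Reactants: 7 (2E)-2-methyl-4-[2,4,6-trihydroxy-3-(2-methylpropanoyl)phenyl]but-2-en-1-yl methyl carbonate
Product: 8 1-[(2R)-4,6-dihydroxy-2-(prop-1-en-2-yl)-2,3-dihydro-1-benzofuran-5-yl]-2-methylpropan-1-one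
Conditions: Pd2(dba)3·CHCl3 (2.5 mol %), (R,R)-DACH-phenyl Trost ligand (7.5 mol %), AcOH (1 equiv), CH2Cl2, rt
Reagents that add atoms: none
Why: Intramolecular Tsuji–Trost asymmetric allylic etherification, known for o-(4-carbonyloxy-3-methylbut-2-enyl)phenols, in which ionisation gives a π-allylpalladium complex, the methoxide released from the carbonate takes the phenol proton, the hydroxyl para to the ketone (the most acidic one, while the other flanking hydroxyl is tied to the carbonyl by a hydrogen bond) attacks the internal allyl terminus in a 5-exo mode, and the chiral pocket of the (R,R) ligand selects the allyl face that leads to C2 (R).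

**Step 6**
Reactants: 8 1-[(2R)-4,6-dihydroxy-2-(prop-1-en-2-yl)-2,3-dihydro-1-benzofuran-5-yl]-2-methylpropan-1-one; 9 Eschenmoser's salt (N,N-dimethylmethyleneiminium iodide)
Product: 10 1-{(2R)-7-[(dimethylamino)methyl]-4,6-dihydroxy-2-(prop-1-en-2-yl)-2,3-dihydro-1-benzofuran-5-yl}-2-methylpropan-1-one
Conditions: 9 (1.05 equiv), CH2Cl2, 0 °C to rt; then cold aq NaHCO3; used without chromatography
Reagents that add atoms: none
Why: Mannich aminomethylation (electrophilic aromatic substitution by a preformed iminium ion) can only occur at C7, the one free ring carbon, and the product stays N-protonated until work-up, which should prevent premature loss of the amine, while the isopropenyl group and C2 are not affected.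

**Step 7**
Reactants: 11 ethyl 3-oxopentanoate; 12 N-methoxy-N-methylpropanamide
Product: 14 ethyl 4-methyl-3,5-dioxoheptanoate, via dilithio dianion 13 (not isolated)
Conditions: LDA (2.2 equiv, commercial solution), THF, −78 to 0 °C; then 12, −78 °C to rt; aq HCl
Reagents that add atoms: none
Why: γ-Acylation of a β-keto ester dianion, in which the more basic terminal carbanion of 13 attacks the Weinreb amide and the chelated tetrahedral adduct survives until the acidic quench, so over-addition and proton exchange are prevented, and the enolisable C4 centre of 14 is racemic and vanishes in step 8.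

**Step 8**
Reactants: 14 ethyl 4-methyl-3,5-dioxoheptanoate
Product: 15 6-ethyl-4-hydroxy-5-methyl-2H-pyran-2-one
Conditions: DBU (1.0 equiv), PhMe, reflux; then aq HCl
Reagents that add atoms: none
Why: Base-induced enol lactonisation of a 3,5-dioxo ester (6-exo-trig attack of the C5 enolate oxygen on the ester carbonyl, loss of ethoxide, enolisation), the laboratory copy of triketide pyrone formation, driven by formation of the aromatic pyronate.

**Step 9**
Reactants: 10 1-{(2R)-7-[(dimethylamino)methyl]-4,6-dihydroxy-2-(prop-1-en-2-yl)-2,3-dihydro-1-benzofuran-5-yl}-2-methylpropan-1-one; 15 6-ethyl-4-hydroxy-5-methyl-2H-pyran-2-one (1.2 equiv)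
Product: 17 3-{[(2R)-4,6-dihydroxy-5-(2-methylpropanoyl)-2-(prop-1-en-2-yl)-2,3-dihydro-1-benzofuran-7-yl]methyl}-6-ethyl-4-hydroxy-5-methyl-2H-pyran-2-one, via o-quinone methide 16 (not isolated)
Conditions: 1,4-dioxane, 80 °C, slow N2 stream; then dilute aq HCl wash
Reagents that add atoms: none
Why: Proton transfer from the acidic pyrone 4-OH of 15 to the dimethylamino group of 10 gives an ammonium pyronate ion pair; on warming, the C6 oxygen (ortho to the benzylic carbon, supported by the para C4–OH) pushes out dimethylamine in an E1cB-type elimination to give o-quinone methide 16, whose exocyclic CH2 is attacked in a 1,4-sense by C3 of the pyronate, and tautomerisation restores both aromatic rings. The closest known reaction type is the thermal C-alkylation of 4-hydroxy-2-pyrones, 4-hydroxycoumarins and cyclic 1,3-diones with phenolic Mannich bases through o-quinone methides, which is also the classical entry to unsymmetrical methylene-bridged acylphloroglucinols, and the event copies the presumed biosynthetic union of the two polyketide halves. In one reagent-free operation the step discards its own activating group, completes the hexasubstituted benzene ring, assembles the whole C24 skeleton and needs no protection of the three acidic OH groups; it closes no ring and creates no stereocentre, and C2 (R) lies outside the reacting π-system and is not touched. Site selectivity on the pyrone is secured because C3 is the only free ring carbon (C5 carries the methyl group) and because O-alkylation is reversible by re-expulsion of the pyronate whereas C-alkylation is not. Self-condensation is excluded because every ring carbon of 10 is substituted, so no aromatic C–H nucleophile competes with 15, and the escape of gaseous dimethylamine drives the sequence forward.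

**Compound list**
1 | phloroglucinol | Oc1cc(O)cc(O)c1 | starting material
2 | isobutyryl chloride | CC(C)C(=O)Cl | starting material
3 | phlorisobutyrophenone | CC(C)C(=O)c1c(O)cc(O)cc1O | intermediate
4 | 2-methyl-2-vinyloxirane (racemic) | CC1(C=C)CO1 | starting material
5 | (E)-4-chloro-2-methylbut-2-en-1-ol | OC/C(C)=C/CCl | intermediate
6 | (E)-4-chloro-2-methylbut-2-en-1-yl methyl carbonate | COC(=O)OC/C(C)=C/CCl | intermediate
7 | (2E)-2-methyl-4-[2,4,6-trihydroxy-3-(2-methylpropanoyl)phenyl]but-2-en-1-yl methyl carbonate | COC(=O)OC/C(C)=C/Cc1c(O)cc(O)c(C(=O)C(C)C)c1O | intermediate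
8 | 1-[(2R)-4,6-dihydroxy-2-(prop-1-en-2-yl)-2,3-dihydro-1-benzofuran-5-yl]-2-methylpropan-1-one | C=C(C)[C@H]1Cc2c(O)c(C(=O)C(C)C)c(O)cc2O1 | intermediate
9 | Eschenmoser's salt | C=[N+](C)C.[I-] | starting material
10 | 1-{(2R)-7-[(dimethylamino)methyl]-4,6-dihydroxy-2-(prop-1-en-2-yl)-2,3-dihydro-1-benzofuran-5-yl}-2-methylpropan-1-one | C=C(C)[C@H]1Cc2c(O)c(C(=O)C(C)C)c(O)c(CN(C)C)c2O1 | intermediate
11 | ethyl 3-oxopentanoate | CCC(=O)CC(=O)OCC | starting material
12 | N-methoxy-N-methylpropanamide | CCC(=O)N(C)OC | starting material
13 | dilithio dianion of ethyl 3-oxopentanoate | [Li+].[Li+].CCOC([O-])=CC([O-])=CC | intermediate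
14 | ethyl 4-methyl-3,5-dioxoheptanoate (racemic, enolisable) | CCC(=O)C(C)C(=O)CC(=O)OCC | intermediate
15 | 6-ethyl-4-hydroxy-5-methyl-2H-pyran-2-one | CCc1oc(=O)cc(O)c1C | intermediate
16 | (2R)-4-hydroxy-7-methylidene-5-(2-methylpropanoyl)-2-(prop-1-en-2-yl)-2,3-dihydro-1-benzofuran-6(7H)-one (o-quinone methide) | C=C(C)[C@H]1CC2=C(O1)C(=C)C(=O)C(C(=O)C(C)C)=C2O | intermediate
17 | 3-{[(2R)-4,6-dihydroxy-5-(2-methylpropanoyl)-2-(prop-1-en-2-yl)-2,3-dihydro-1-benzofuran-7-yl]methyl}-6-ethyl-4-hydroxy-5-methyl-2H-pyran-2-one | C=C(C)[C@H]1Cc2c(O)c(C(=O)C(C)C)c(O)c(Cc3c(O)c(C)c(CC)oc3=O)c2O1 | target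

**Step count**
Total step count: 9
Longest linear sequence: 6 (steps 2, 3, 4, 5, 6, 9)

**Steps most likely to fail**

**Step 5.**
- What may go wrong: the hydroxyl between the ketone and the side chain may compete for the allyl terminus. Facial discrimination may be insufficient on this electron-poor phenol. The product ether may re-ionise slowly, which would erode the configuration.
- Fallback (from 1 and 6, back at 8): the ring closure is moved to a stage at which the two hydroxyls flanking the side chain are equivalent, and the ketone is brought in afterwards by directed metalation. C-allylation of excess 1 with 6 (DBU, THF) should give (E)-2-methyl-4-(2,4,6-trihydroxyphenyl)but-2-en-1-yl methyl carbonate F1. The same Pd/(R,R)-ligand cyclisation can then only give (2R)-2-(prop-1-en-2-yl)-2,3-dihydro-1-benzofuran-4,6-diol F2. MOMCl/i-Pr2NEt gives (2R)-4,6-bis(methoxymethoxy)-2-(prop-1-en-2-yl)-2,3-dihydro-1-benzofuran F3. Directed ortho-lithiation at C5 between the two OMOM groups (n-BuLi, THF, −78 to 0 °C) and a quench with N-methoxy-N-methylisobutyramide gives 1-[(2R)-4,6-bis(methoxymethoxy)-2-(prop-1-en-2-yl)-2,3-dihydro-1-benzofuran-5-yl]-2-methylpropan-1-one F4. HCl in MeOH then releases 8.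

**Step 4.**
- What may go wrong: O-alkylation, a second alkylation at the remaining ring carbon, and dearomatising geminal alkylation.
- Fallback (from 3 and 4, back at 7): the C–C bond is made under neutral Pd(0) catalysis, where O-allylation is reversible and C-allylation is not. Tsuji–Trost 1,4-opening of vinyl epoxide 4 by 3 (Pd(PPh3)4 cat., THF, rt) should give 1-{2,4,6-trihydroxy-3-[(2E)-4-hydroxy-3-methylbut-2-en-1-yl]phenyl}-2-methylpropan-1-one F5. Exhaustive methoxycarbonylation (ClCO2Me, pyridine) gives the tetrakis(methyl carbonate) F6. The three aryl carbonates are much better acyl donors than the alkyl carbonate, so they are removed selectively with NH3 in MeOH at 0 °C to give 7.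

**Step 9.**
- What may go wrong: the quinone methide may tautomerise through the C3 methylene, which would aromatise the five-membered ring and destroy the stereocentre. It may also self-react. On prolonged heating, retro-Michael scrambling of the methylene bridge is possible.
- Fallback (from 8, back at 17): the bridge carbon is introduced at the aldehyde level and the same bond is made by condensation and reduction at room temperature. Vilsmeier–Haack formylation of 8 (POCl3, DMF, EtOAc, 0 °C to rt; aqueous hydrolysis) should give (2R)-4,6-dihydroxy-5-(2-methylpropanoyl)-2-(prop-1-en-2-yl)-2,3-dihydro-1-benzofuran-7-carbaldehyde F7. Organocatalytic three-component reductive alkylation with 15 (L-proline cat., Hantzsch ester, CH2Cl2–EtOH, rt) proceeds by Knoevenagel condensation to the 3-(arylmethylidene)pyran-2,4-dione F8. F8 is reduced in the flask by conjugate hydride transfer to give 17.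

**Further compounds**
F1 | step 5 | (E)-2-methyl-4-(2,4,6-trihydroxyphenyl)but-2-en-1-yl methyl carbonate | COC(=O)OC/C(C)=C/Cc1c(O)cc(O)cc1O
F2 | step 5 | (2R)-2-(prop-1-en-2-yl)-2,3-dihydro-1-benzofuran-4,6-diol | C=C(C)[C@H]1Cc2c(O)cc(O)cc2O1
F3 | step 5 | (2R)-4,6-bis(methoxymethoxy)-2-(prop-1-en-2-yl)-2,3-dihydro-1-benzofuran | C=C(C)[C@H]1Cc2c(OCOC)cc(OCOC)cc2O1
F4 | step 5 | 1-[(2R)-4,6-bis(methoxymethoxy)-2-(prop-1-en-2-yl)-2,3-dihydro-1-benzofuran-5-yl]-2-methylpropan-1-one | C=C(C)[C@H]1Cc2c(OCOC)c(C(=O)C(C)C)c(OCOC)cc2O1
F5 | step 4 | 1-{2,4,6-trihydroxy-3-[(2E)-4-hydroxy-3-methylbut-2-en-1-yl]phenyl}-2-methylpropan-1-one | OC/C(C)=C/Cc1c(O)cc(O)c(C(=O)C(C)C)c1O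
F6 | step 4 | tetrakis(methyl carbonate) of F5 | COC(=O)OC/C(C)=C/Cc1c(OC(=O)OC)cc(OC(=O)OC)c(C(=O)C(C)C)c1OC(=O)OC
F7 | step 9 | (2R)-4,6-dihydroxy-5-(2-methylpropanoyl)-2-(prop-1-en-2-yl)-2,3-dihydro-1-benzofuran-7-carbaldehyde | C=C(C)[C@H]1Cc2c(O)c(C(=O)C(C)C)c(O)c(C=O)c2O1
F8 | step 9 | 3-{[(2R)-4,6-dihydroxy-5-(2-methylpropanoyl)-2-(prop-1-en-2-yl)-2,3-dihydro-1-benzofuran-7-yl]methylidene}-6-ethyl-5-methyl-2H-pyran-2,4(3H)-dione | C=C(C)[C@H]1Cc2c(O)c(C(=O)C(C)C)c(O)c(C=C3C(=O)OC(CC)=C(C)C3=O)c2O1
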